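The numbers in the tables come from a simulation from invented constants; scatter was added.

The sum of free starting material, ring, open dimer, side product and quenched substrate stayed at the charge in the flask, so I followed the one step that feeds ring: free starting material closing.

| flask | starting material | protic impurity | temperature | remark | time |
|---|---|---|---|---|---|
| summer | 0.055 M | 0.0275 M | 0 °C | the very flask that is asked about, followed so far |  |
| dawn | 0.055 M | 0.0275 M | −15 °C | run made earlier |  |
| flask | 0.055 M | 0.0275 M | 0 °C |  | 10 h |

- summer (time / h: ring / %): 0.417: 13.3; 1.33: 23.9; 2.00: 28.8; 3.00: 31.2; 5.00: 35.0; 6.00: 37.1
- dawn (time / h: ring / %): 0.833: 3.1; 3.00: 8.4; 4.00: 8.3; 6.00: 11.1; 10.0: 13.7; 12.0: 15.2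

(readings scatter by 0.5 percentage points)

- ring, in percent of the starting material first charged, at 10 h
- what to do for the largest gain in ring; "none" if nothing gains more than 2 percentage points (north-east / north / south / west / none)
- ring present, with what was taken out counted in, in percent of the starting material first charged, after north-east
- ring present, with what was taken out counted in, in percent of the starting material first charged, after west

- north-east: change nothing and wait 5.0 h more
- north: at 10 h raise the temperature by 20 K, then wait 5.0 h
- south: at 10 h add starting material, 50.0% of the amount charged, then wait 5.0 h
- west: at 10 h take out 90% of the ring then present, then wait 5.0 h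

- percent here means starting material units held: one open dimer or side product counts as two
- ring that was removed still counts
- what may be going on: starting material -> ring; starting material + ring -> side product; starting material + protic impurity -> quenched substrate; 2 starting material <-> open dimer
- additions bring no volume worth counting

The summer run is this flask followed so far. Its first reading, 13.3% at 0.417 h, gave 3.14 h as the closing lifetime, the first-order time in which free starting material turns into ring. My doubt was that c(starting material) may already have fallen by that reading, which would make this lifetime too long, but I had no better reading. From 3.00 h to 6.00 h the ring gained 5.9 percentage points, so: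

free share = closing lifetime × gain per hour = 6.17%

Held steady, that share would add 7.9 points by 10 h. But the dawn run's gain per hour fell by a factor 0.759 from its middle stretch to its last, so I applied that factor once:

ring at 10 h = 43.1%

Applying it twice over the further 5.0 h gave 48.7% for north-east, and I put west level with that.

The first readings of the two runs differ in speed by a factor 8.57. Scaled to 20 K, that is a factor 17.5, and the closing lifetime becomes 0.179 h. Taken straight, this gives 1.31 times the charge, which is impossible, being more than the 57 points not yet ring. So the stream must collapse, and the readings did not show how much of that room can return. For south, half the flask's gain at 5.00 h gave 18 points, and north needed 30.7% of the room to match it. I chose north, as a bet.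

The forecast gave 43.5%, south, 48% and 49%, holding that “Adding fresh starting material, with the impurity largely consumed, should give the largest gain”.

The flask gave ring 39.2% at 10 h. North gained most, 30 points against 23 points for south. North-east reached 41.9% and west 42.2%.

    starting material → ring (k = 0.00710 min⁻¹, Ea = 93.0 kJ mol⁻¹)
    starting material + ring → side product (k = 0.0250 M⁻¹ min⁻¹, Ea = 59.0 kJ mol⁻¹)
    starting material + protic impurity → quenched substrate (k = 0.160 M⁻¹ min⁻¹, Ea = 43.0 kJ mol⁻¹)
    2 starting material ⇌ open dimer (K = 480 M⁻¹, k = 0.200 M⁻¹ min⁻¹, Ea = 60.0 kJ mol⁻¹, ΔH = −40.0 kJ mol⁻¹)
    (constants at 0 °C)

The neighbour charged with 0.11 M of protic impurity stood at ring 23.5% after 10 h, against 39.2% in the flask. Ring present over 10 h, times the closing lifetime, is a mean free share, and the lifetime cancels in the ratio, so by ring present the neighbour's mean free share stood at 59.9% of the flask's. At its end the neighbour held 0.483% free starting material, and 51.5% stood as quenched substrate.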